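## Structural features

The target is a flavonol. Rings A and C form a 4H-chromen-4-one, ring B (4-hydroxy-3-methoxyphenyl) sits on C2, and C3 carries a hydroxyl. Ring A is a 1,2,3,5-tetraoxygenated benzene in which each oxygen has a different partner: a free hydroxyl at C5 (hydrogen-bonded to the C4 carbonyl), a 3-methylbut-2-enyl (prenyl) ether at C7, a methyl ether at C8 and the ring oxygen O1 at C8a; only C6 bears hydrogen. There is no stereocentre and no geometrical isomerism, so the task is one of regiochemistry and functional-group tolerance. The fragile parts are the prenyl aryl ether and the 3-hydroxy enone. The prenyl ether is ionised by acid, reduced by hydrogenation, attacked by electrophilic oxidants, open to aromatic Claisen rearrangement on strong heating, and is an allylic ether towards zerovalent palladium. The anion of the 3-hydroxy enone is oxidised by air. The real difficulty is to place four different oxygen substituents around ring A and to reach the C3 oxidation level without a late oxidation that the prenyl double bond would not survive. The key step uses the tetrasubstituted C2=C3 bond of ring C. C2 bears O1 and C1' of ring B, which is the pattern of the carbonyl carbon of a ring B benzoate on the C8a phenol. C3 bears an oxygen and the C4 carbonyl, which is the pattern of the carbon of an alkoxy-substituted acyl ylide tied through C4 to C4a.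

## Logic of the disconnections

22 to 21: the O4'–Si bond and the O3–CH2 and O5–CH2 bonds of two 2-(trimethylsilyl)ethyl ethers are cut. All three masks answer to fluoride, so neither acid nor hydrogen meets the prenyl ether. Nothing is gained in skeleton; the gain is that the three acidic hydroxyls stay silent through the ylide chemistry. The forward step must fragment two carbon-based silylethyl ethers under conditions the flavonolate tolerates.

21 to 20: the C2=C3 bond is cut and ring C opens. C2 is at the ester oxidation level and C3 carries oxygen and the acyl carbon C4, so the retron of an ester Wittig olefination is present. The bicyclic core becomes a benzene ring with two ortho substituents, and the flavonol oxidation level is already built in. The forward step demands that a fully substituted ylide carbon add to an ester carbonyl within the same molecule.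

20 to 17 and 3 (through 18 and 19): the C3–C4 bond is cut. Acyl ylides arise by C-acylation of a simpler ylide, and C3 arrives together with O3 and phosphorus. This leaves a benzoic acid and a one-carbon reagent. The forward step demands neutral activation of the acid and acylation at the acid chloride in preference to the aryl ester.

3 to 1 and 2: the P–CH2 bond is cut; quaternisation of a phosphine by an α-chloro ether is the only demand.

17 to 16: the carboxyl group is traced back to an aldehyde. An aldehyde passes through the phenol chemistry without an ester to hydrolyse beside the aryl ester and without a decarboxylation-prone salicylic acid. The oxidation must spare the prenyl alkene and the electron-rich ring.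

16 to 12 and 15: the ester bond between the C8a oxygen and the ring B carbonyl (later O1–C2) is cut. This is the convergent point: all of ring B arrives in one piece. The forward step must acylate a hindered, hydrogen-bonded phenol.

15 to 13: the O4'–Si bond is cut; the acid must be freed again after double silylation.

12 to 11 to 10: first the O7–prenyl bond, then the two acetal bonds at the oxygens ortho and para to the formyl group. In 11 the para hydroxyl is the more acidic and the ortho hydroxyl is chelated, which is what tells the later O7 from the later O1. The acetal removal must leave the silylethyl ether in place.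

10 to 8 (through 9): the bond between C4a and the formyl carbon is cut. In 8 the two ring hydrogens are equivalent by symmetry and each lies between two ether oxygens, so one lithiation site exists. This removes the only substituent that breaks the symmetry.

8 to 7 to 5 (through 6) to 4: the O5–CH2 bond, then the C5–O bond by way of a C–B bond, then the two acetals. C5 of 5 is meta to both acetal oxygens and out of reach of electrophilic substitution, but it is the only C–H without an ortho substituent, which is the selection rule of iridium-catalysed borylation. Compound 4 already holds the methoxy group between two oxygens.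

## Other disconnections considered

Alternative 1: The cut lies in ring A, through C8–C8a and C4a–C5, so that the benzene ring is assembled from the furan A1 (4-(benzyloxy)-2-[(tert-butyldimethylsilyl)oxy]furan) and methyl 3-bromopropiolate A2. In the forward sense the electron-rich C5 terminus of A1 should bond to the bromine-bearing alkyne carbon in a (4+2) cycloaddition. The oxygen bridge should then open at the silyloxy bridgehead and tautomerise to the benzoate A3 (methyl 4-(benzyloxy)-2-bromo-6-[(tert-butyldimethylsilyl)oxy]-3-hydroxybenzoate).
- In its favour: every ring A position comes out different by construction (silyl at O5, benzyl at O7, free hydroxyl at C8 ready for methylation, bromine at C8a), and C4 arrives at the acid oxidation level. On positional differentiation this is the equal of the chosen plan or better, since the chosen plan relies on symmetry up to 10 and on chelation in step 7. It also needs no late aldehyde oxidation.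
- Against it here: C8a carries bromine, not oxygen, so a C–O bond must still be made on a hexasubstituted, electron-rich arene. The benzyl group at O7 must be exchanged for prenyl by a method that spares the aryl bromide. A1 is a moisture-sensitive diene that itself takes several steps.
- Comparison: this alternative does not address ring C or the C3 oxygen, so a ring-closing plan such as that of step 12 would still be needed after it. It should be longer than the six steps that lead to 12. Its mechanistic risk (regiochemistry and bridge opening of a cycloadduct) sits early, while that of the chosen plan sits late.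

Alternative 2: The cut again lies in ring A, through C8–C8a and C6–C7, but ring A is built last on a finished ring C. The pyranone A4 (5-acetyl-2-[3-methoxy-4-(methoxymethoxy)phenyl]-3-(methoxymethoxy)-6-(methylsulfanyl)-4H-pyran-4-one) would take up the lithium enolate of methyl methoxyacetate A5 by addition–elimination at the sulfur-bearing carbon. The acetyl enolate would then condense onto the new ester, and enolisation would give the flavone A6 (5,7-dihydroxy-8,3'-dimethoxy-3,4'-bis(methoxymethoxy)flavone).
- In its favour: the C8 methoxy group is delivered by the reagent and cannot be misplaced. O5 and O7 arrive free and differ by chelation, so prenylation at O7 would follow directly. O3 and ring B are already present. On ring A regiochemistry and on protecting groups for ring A this is better than the chosen plan, and after A6 only two operations would remain.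
- Against it here: A4 is a densely functionalised pyranone whose own synthesis is likely to outweigh the whole ring A sequence of the chosen plan. A4 offers a hard ester enolate several electrophilic sites (C2, C4, the acetyl carbonyl) and an acidic acetyl group, so ring opening or simple proton transfer may compete. The acetals at O3 and O4' would have to leave under acid after the prenyl ether is in place.
- Comparison: the chosen key step is a neutral thermal closure with one possible electrophile, whereas this one is a strongly basic cascade with several. Step economy is better at the end and worse at the front.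

Alternative 3: The cut removes three bonds of ring C at once, C4a–C4, C4–C3 and O1–C2. The iodophenol A7 (2-iodo-6-methoxy-3-(methoxymethoxy)-5-[(3-methylbut-2-en-1-yl)oxy]phenol), carbon monoxide A9 and the alkyne A8 (4-ethynyl-2-methoxy-1-(methoxymethoxy)benzene) would be joined under palladium catalysis with an amine base. Oxidative addition of zerovalent palladium, insertion of A9 and coupling with A8 would give an ynone, and the phenol would close onto it in a 6-endo-dig fashion to the flavone A10 (5,4'-bis(methoxymethoxy)-8,3'-dimethoxy-7-(prenyloxy)flavone).
- In its favour: it is the most convergent of all the plans. It needs no aldehyde, no acid activation and no stoichiometric phosphorus. On convergence, atom economy and step count to the flavone core it is better than the chosen plan.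
- Against it here: A10 has hydrogen at C3, so the flavonol oxygen must be put in afterwards on the most advanced intermediate, by metalation–borylation–oxidation or by an electrophilic oxidant that also threatens the prenyl alkene. The 5-exo-dig closure to an aurone competes with the 6-endo mode. The aryl iodide lies between two oxygen substituents on an electron-rich ring. The prenyl ether is an allylic ether in the presence of zerovalent palladium. The acetals again call for acid at the end.
- Comparison: this alternative reaches the ring system faster but at the wrong oxidation level. The chosen plan spends more steps on ring A but brings C3 in with its oxygen and ends with a single non-acidic deprotection.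

Key step: step 12

Remark on the chemistry: O5 is carried as a 2-(trimethylsilyl)ethyl ether and O4' as a tert-butyldimethylsilyl ether, not as methoxymethyl acetals, because an acetal oxygen ortho to an acid chloride can cyclise onto it with loss of chloromethane and because acid at the end would endanger the prenyl ether; the connectivity of 20 and 21 was checked atom by atom against the target and needed no correction.

## Route

Step 1
Reactants: 1 2-(trimethylsilyl)ethoxymethyl chloride; 2 triphenylphosphine
Product: 3 {[2-(trimethylsilyl)ethoxy]methyl}triphenylphosphonium chloride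
Conditions: toluene, 80 °C; salt collected by filtration
Reagents that add atoms: none
Why: SN2 quaternisation of the phosphine by the reactive α-chloro ether, the usual preparation of an alkoxymethyl Wittig salt.

Step 2
Reactants: 4 2-methoxyresorcinol
Product: 5 2-methoxy-1,3-bis(methoxymethoxy)benzene
Conditions: MOMCl (2.5 equiv), i-Pr2NEt, CH2Cl2, 0 °C → rt
Reagents that add atoms: chloromethyl methyl ether, COCCl
Why: Williamson-type O-alkylation of both phenols; the acetals keep the arene symmetric and later direct the lithiation.

Step 3
Reactants: 5 2-methoxy-1,3-bis(methoxymethoxy)benzene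
Product: 7 4-methoxy-3,5-bis(methoxymethoxy)phenol, via arylboronic pinacol ester 6 (not isolated)
Conditions: [Ir(OMe)(cod)]2 (1.5 mol %), 4,4'-di-tert-butyl-2,2'-bipyridine (3 mol %), B2pin2 (0.7 equiv), THF, 80 °C; then aq. NaOH, 30% H2O2, 0 °C
Reagents that add atoms: hydrogen peroxide, OO
Why: Iridium-catalysed aromatic C–H borylation is sterically controlled and should take the only C–H without an ortho substituent (C5, para to the methoxy group); basic peroxide then converts the C–B bond into C–O by 1,2-aryl migration in the same pot.

Step 4
Reactants: 7 4-methoxy-3,5-bis(methoxymethoxy)phenol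
Product: 8 2-methoxy-1,3-bis(methoxymethoxy)-5-[2-(trimethylsilyl)ethoxy]benzene
Conditions: Me3SiCH2CH2OH (1.3 equiv), PPh3 (2), DIAD, THF, 0 °C → rt
Reagents that add atoms: 2-(trimethylsilyl)ethanol, C[Si](C)(C)CCO
Why: Mitsunobu etherification of an unhindered phenol with a primary alcohol; the silylethyl ether is not an acetal, so it should survive step 6 and cannot attack the later acid chloride.

Step 5
Reactants: 8 2-methoxy-1,3-bis(methoxymethoxy)-5-[2-(trimethylsilyl)ethoxy]benzene
Product: 10 3-methoxy-2,4-bis(methoxymethoxy)-6-[2-(trimethylsilyl)ethoxy]benzaldehyde, via aryllithium 9 (not isolated)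
Conditions: n-BuLi (1.2 equiv), THF, −78 → 0 °C; DMF, −78 °C → rt; aq. NH4Cl
Reagents that add atoms: N,N-dimethylformamide, CN(C)C=O
Why: Directed ortho-metalation: the two ring hydrogens are equivalent by symmetry and each lies between an acetal oxygen and an ether oxygen, so lithiation and formylation can give only one aldehyde; silicon bearing only carbon substituents is not an electrophile for the aryllithium at low temperature.

Step 6
Reactants: 10 3-methoxy-2,4-bis(methoxymethoxy)-6-[2-(trimethylsilyl)ethoxy]benzaldehyde
Product: 11 2,4-dihydroxy-3-methoxy-6-[2-(trimethylsilyl)ethoxy]benzaldehyde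
Conditions: HCl (1 M in MeOH), THF, 40 °C
Reagents that add atoms: none
Why: Acid-catalysed acetal exchange with methanol removes both methoxymethyl groups as dimethoxymethane; the silylethyl aryl ether has no acetal carbon and should be inert to dilute methanolic acid.

Step 7
Reactants: 11 2,4-dihydroxy-3-methoxy-6-[2-(trimethylsilyl)ethoxy]benzaldehyde
Product: 12 2-hydroxy-3-methoxy-4-[(3-methylbut-2-en-1-yl)oxy]-6-[2-(trimethylsilyl)ethoxy]benzaldehyde
Conditions: prenyl bromide (1.05 equiv), K2CO3 (1.1 equiv), acetone, rt → 40 °C
Reagents that add atoms: 1-bromo-3-methylbut-2-ene, CC(C)=CCBr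
Why: Williamson ether synthesis under weak base: the hydroxyl para to the formyl group is the more acidic and is free, while the ortho hydroxyl is chelated to the aldehyde, so monoalkylation should occur at the oxygen that becomes O7.

Step 8
Reactants: 13 vanillic acid
Product: 15 4-[(tert-butyldimethylsilyl)oxy]-3-methoxybenzoic acid, via bis-silylated vanillic acid 14 (not isolated)
Conditions: TBSCl (2.3 equiv), imidazole, DMF, rt; then AcOH–THF–H2O, rt
Reagents that add atoms: tert-butyldimethylsilyl chloride, CC(C)(C)[Si](C)(C)Cl
Why: Silylation of phenol and acid followed by selective solvolysis of the far more labile silyl ester, the standard protection of a hydroxybenzoic acid.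

Step 9
Reactants: 12 2-hydroxy-3-methoxy-4-[(3-methylbut-2-en-1-yl)oxy]-6-[2-(trimethylsilyl)ethoxy]benzaldehyde; 15 4-[(tert-butyldimethylsilyl)oxy]-3-methoxybenzoic acid
Product: 16 2-formyl-6-methoxy-5-[(3-methylbut-2-en-1-yl)oxy]-3-[2-(trimethylsilyl)ethoxy]phenyl 4-[(tert-butyldimethylsilyl)oxy]-3-methoxybenzoate
Conditions: EDC·HCl (1.5 equiv), DMAP (0.3 equiv), CH2Cl2, 0 °C → rt
Reagents that add atoms: none
Why: Steglich esterification: carbodiimide activation and acyl transfer through the acylpyridinium ion should acylate the hindered, chelated phenol without a base that would disturb the aldehyde or the silyl ether.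

Step 10
Reactants: 16 2-formyl-6-methoxy-5-[(3-methylbut-2-en-1-yl)oxy]-3-[2-(trimethylsilyl)ethoxy]phenyl 4-[(tert-butyldimethylsilyl)oxy]-3-methoxybenzoate
Product: 17 2-({4-[(tert-butyldimethylsilyl)oxy]-3-methoxybenzoyl}oxy)-3-methoxy-4-[(3-methylbut-2-en-1-yl)oxy]-6-[2-(trimethylsilyl)ethoxy]benzoic acid
Conditions: NaClO2 (3 equiv), NaH2PO4, 2-methyl-2-butene (30 equiv), t-BuOH–THF–H2O, 0 °C → rt
Reagents that add atoms: sodium chlorite, [Na+].[O-]Cl=O
Why: Pinnick oxidation at about pH 4 leaves the aryl ester alone; the large excess of 2-methyl-2-butene should scavenge hypochlorous acid before it reaches the prenyl double bond or the activated ring position.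

Step 11
Reactants: 17 2-({4-[(tert-butyldimethylsilyl)oxy]-3-methoxybenzoyl}oxy)-3-methoxy-4-[(3-methylbut-2-en-1-yl)oxy]-6-[2-(trimethylsilyl)ethoxy]benzoic acid; 3 {[2-(trimethylsilyl)ethoxy]methyl}triphenylphosphonium chloride
Product: 20 2-{2-[2-(trimethylsilyl)ethoxy]-2-(triphenyl-λ5-phosphanylidene)acetyl}-6-methoxy-5-[(3-methylbut-2-en-1-yl)oxy]-3-[2-(trimethylsilyl)ethoxy]phenyl 4-[(tert-butyldimethylsilyl)oxy]-3-methoxybenzoate, via acid chloride 18 (not isolated), via alkoxymethylene ylide 19 (not isolated)
Conditions: 17, 1-chloro-N,N,2-trimethylprop-1-en-1-amine (1.05 equiv), CH2Cl2, 0 °C → rt; separately 3 (2.2 equiv), NaN(SiMe3)2 (2.1 equiv), THF, −78 → 0 °C; 18 added to 19 at −78 °C, → −20 °C; pH 7 buffer, short neutral alumina plug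
Reagents that add atoms: none
Why: The α-chloroenamine gives the acid chloride without releasing HCl, and C-acylation of the ylide followed by transylidation (the second equivalent of ylide removes the α-proton of the acylphosphonium salt) gives the stabilised acyl ylide. At −78 °C the acid chloride is far more electrophilic than the aryl ester, and the slight deficit of amide base leaves no free strong base.

Step 12
Reactants: 20 2-{2-[2-(trimethylsilyl)ethoxy]-2-(triphenyl-λ5-phosphanylidene)acetyl}-6-methoxy-5-[(3-methylbut-2-en-1-yl)oxy]-3-[2-(trimethylsilyl)ethoxy]phenyl 4-[(tert-butyldimethylsilyl)oxy]-3-methoxybenzoate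
Product: 21 2-{4-[(tert-butyldimethylsilyl)oxy]-3-methoxyphenyl}-8-methoxy-7-[(3-methylbut-2-en-1-yl)oxy]-3,5-bis[2-(trimethylsilyl)ethoxy]-4H-chromen-4-one
Conditions: toluene (0.02 M), 110 °C, argon
Reagents that add atoms: none
Why: Proposed new method: the ylide carbon of 20 (future C3) adds to the carbonyl carbon of the neighbouring aryl ester (future C2), the betaine closes to an oxaphosphetane, and cycloreversion expels Ph3P=O to leave the C2=C3 bond; the closest known reaction type is the intramolecular Wittig olefination of the ester in (2-acyloxybenzoyl)methylenephosphoranes, which gives chromones and flavones, and the new element is the alkoxy group on the ylide carbon, which makes the alkene tetrasubstituted. Ring C closes in a 6-exo-trig mode, with the ylide carbon as nucleophile, the ester C=O as exocyclic acceptor and C4, C4a, C8a and O1 as tether. No stereocentre forms and the new double bond is endocyclic, so no isomer can arise. The oxygen lone pair on the ylide carbon should raise its nucleophilicity relative to the unsubstituted acyl ylide and so offset the added steric demand, and formation of the P=O bond and of the pyranone makes the collapse irreversible. The selectivity needed is attack by carbon on the ester carbonyl within the same molecule: the 1,2-relationship of the two groups on ring A holds them in a six-membered arrangement, high dilution disfavours intermolecular olefination, and 20 contains no other carbonyl electrophile. Acyl transfer to the enolate oxygen of the ylide is reversible, and if the tetrahedral intermediate expels the phenoxide, the phenoxide can re-add to the new ketone beside phosphorus and lose Ph3P=O, so both detours should lead to 21. The medium is neutral and aprotic and should spare the silicon-based groups and the prenyl ether as long as the temperature stays below that of the aromatic Claisen rearrangement.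

Step 13
Reactants: 21 2-{4-[(tert-butyldimethylsilyl)oxy]-3-methoxyphenyl}-8-methoxy-7-[(3-methylbut-2-en-1-yl)oxy]-3,5-bis[2-(trimethylsilyl)ethoxy]-4H-chromen-4-one
Product: 22 3,5-dihydroxy-2-(4-hydroxy-3-methoxyphenyl)-8-methoxy-7-[(3-methylbut-2-en-1-yl)oxy]-4H-chromen-4-one (CNP0210396.0)
Conditions: Bu4NF (1 M in THF, 6 equiv), DMF, 0 → 60 °C, argon; aq. NH4Cl
Reagents that add atoms: none
Why: Fluoride attacks silicon: the aryl silyl ether is cleaved directly, and each 2-(trimethylsilyl)ethyl ether should fragment by β-elimination (fluorotrimethylsilane and ethene) because the oxygen leaves as a phenoxide or as the stabilised C3 enolate. No acid, hydrogen or electrophile meets the prenyl ether.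

## Compound list

1 | 2-(trimethylsilyl)ethoxymethyl chloride | C[Si](C)(C)CCOCCl | starting material
2 | triphenylphosphine | c1ccc(cc1)P(c1ccccc1)c1ccccc1 | starting material
3 | {[2-(trimethylsilyl)ethoxy]methyl}triphenylphosphonium chloride | C[Si](C)(C)CCOC[P+](c1ccccc1)(c1ccccc1)c1ccccc1.[Cl-] | intermediate
4 | 2-methoxyresorcinol | COc1c(O)cccc1O | starting material
5 | 2-methoxy-1,3-bis(methoxymethoxy)benzene | COCOc1cccc(OCOC)c1OC | intermediate
6 | 2-[4-methoxy-3,5-bis(methoxymethoxy)phenyl]-4,4,5,5-tetramethyl-1,3,2-dioxaborolane | COCOc1cc(B2OC(C)(C)C(C)(C)O2)cc(OCOC)c1OC | intermediate (not isolated)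
7 | 4-methoxy-3,5-bis(methoxymethoxy)phenol | COCOc1cc(O)cc(OCOC)c1OC | intermediate
8 | 2-methoxy-1,3-bis(methoxymethoxy)-5-[2-(trimethylsilyl)ethoxy]benzene | COCOc1cc(OCC[Si](C)(C)C)cc(OCOC)c1OC | intermediate
9 | {3-methoxy-2,4-bis(methoxymethoxy)-6-[2-(trimethylsilyl)ethoxy]phenyl}lithium | [Li]c1c(OCOC)c(OC)c(OCOC)cc1OCC[Si](C)(C)C | intermediate (not isolated)
10 | 3-methoxy-2,4-bis(methoxymethoxy)-6-[2-(trimethylsilyl)ethoxy]benzaldehyde | O=Cc1c(OCOC)c(OC)c(OCOC)cc1OCC[Si](C)(C)C | intermediate
11 | 2,4-dihydroxy-3-methoxy-6-[2-(trimethylsilyl)ethoxy]benzaldehyde | O=Cc1c(O)c(OC)c(O)cc1OCC[Si](C)(C)C | intermediate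
12 | 2-hydroxy-3-methoxy-4-[(3-methylbut-2-en-1-yl)oxy]-6-[2-(trimethylsilyl)ethoxy]benzaldehyde | O=Cc1c(O)c(OC)c(OCC=C(C)C)cc1OCC[Si](C)(C)C | intermediate
13 | vanillic acid | COc1cc(C(=O)O)ccc1O | starting material
14 | tert-butyldimethylsilyl 4-[(tert-butyldimethylsilyl)oxy]-3-methoxybenzoate | COc1cc(C(=O)O[Si](C)(C)C(C)(C)C)ccc1O[Si](C)(C)C(C)(C)C | intermediate (not isolated)
15 | 4-[(tert-butyldimethylsilyl)oxy]-3-methoxybenzoic acid | COc1cc(C(=O)O)ccc1O[Si](C)(C)C(C)(C)C | intermediate
16 | 2-formyl-6-methoxy-5-[(3-methylbut-2-en-1-yl)oxy]-3-[2-(trimethylsilyl)ethoxy]phenyl 4-[(tert-butyldimethylsilyl)oxy]-3-methoxybenzoate | O=Cc1c(OC(=O)c2ccc(O[Si](C)(C)C(C)(C)C)c(OC)c2)c(OC)c(OCC=C(C)C)cc1OCC[Si](C)(C)C | intermediate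
17 | 2-({4-[(tert-butyldimethylsilyl)oxy]-3-methoxybenzoyl}oxy)-3-methoxy-4-[(3-methylbut-2-en-1-yl)oxy]-6-[2-(trimethylsilyl)ethoxy]benzoic acid | OC(=O)c1c(OC(=O)c2ccc(O[Si](C)(C)C(C)(C)C)c(OC)c2)c(OC)c(OCC=C(C)C)cc1OCC[Si](C)(C)C | intermediate
18 | 2-({4-[(tert-butyldimethylsilyl)oxy]-3-methoxybenzoyl}oxy)-3-methoxy-4-[(3-methylbut-2-en-1-yl)oxy]-6-[2-(trimethylsilyl)ethoxy]benzoyl chloride | ClC(=O)c1c(OC(=O)c2ccc(O[Si](C)(C)C(C)(C)C)c(OC)c2)c(OC)c(OCC=C(C)C)cc1OCC[Si](C)(C)C | intermediate (not isolated)
19 | {[2-(trimethylsilyl)ethoxy]methylidene}triphenyl-λ5-phosphane | C[Si](C)(C)CCOC=P(c1ccccc1)(c1ccccc1)c1ccccc1 | intermediate (not isolated)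
20 | 2-{2-[2-(trimethylsilyl)ethoxy]-2-(triphenyl-λ5-phosphanylidene)acetyl}-6-methoxy-5-[(3-methylbut-2-en-1-yl)oxy]-3-[2-(trimethylsilyl)ethoxy]phenyl 4-[(tert-butyldimethylsilyl)oxy]-3-methoxybenzoate | C[Si](C)(C)CCOC(=P(c1ccccc1)(c1ccccc1)c1ccccc1)C(=O)c1c(OCC[Si](C)(C)C)cc(OCC=C(C)C)c(OC)c1OC(=O)c1ccc(O[Si](C)(C)C(C)(C)C)c(OC)c1 | intermediate
21 | 2-{4-[(tert-butyldimethylsilyl)oxy]-3-methoxyphenyl}-8-methoxy-7-[(3-methylbut-2-en-1-yl)oxy]-3,5-bis[2-(trimethylsilyl)ethoxy]-4H-chromen-4-one | COc1cc(-c2oc3c(OC)c(OCC=C(C)C)cc(OCC[Si](C)(C)C)c3c(=O)c2OCC[Si](C)(C)C)ccc1O[Si](C)(C)C(C)(C)C | intermediate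
22 | 3,5-dihydroxy-2-(4-hydroxy-3-methoxyphenyl)-8-methoxy-7-[(3-methylbut-2-en-1-yl)oxy]-4H-chromen-4-one | COc1cc(-c2oc3c(OC)c(OCC=C(C)C)cc(O)c3c(=O)c2O)ccc1O | target

## Step count and least certain steps

Total step count: 13. Longest linear sequence: 11 steps (steps 2–7 and 9–13, from 4 to 22); steps 1 and 8 are side branches.

Step 12 (key step, the proposed new method). The fully substituted, oxygen-bearing ylide carbon may add too slowly to the hindered ester. At the temperature then required, aromatic Claisen rearrangement of the prenyl ether or thermal loss of a silylethyl group could overtake ring closure. The fallback uses known chemistry, sets out from 18 and returns at 22. Two equivalents of methylenetriphenylphosphorane (from CH3PPh3Br and NaN(SiMe3)2) should convert 18 into 2-[2-(triphenyl-λ5-phosphanylidene)acetyl]-6-methoxy-5-[(3-methylbut-2-en-1-yl)oxy]-3-[2-(trimethylsilyl)ethoxy]phenyl 4-[(tert-butyldimethylsilyl)oxy]-3-methoxybenzoate F1. Heating F1 in toluene is the established ester Wittig closure and should give 2-{4-[(tert-butyldimethylsilyl)oxy]-3-methoxyphenyl}-8-methoxy-7-[(3-methylbut-2-en-1-yl)oxy]-5-[2-(trimethylsilyl)ethoxy]-4H-chromen-4-one F2. Lithiation at C3 with LiN(i-Pr)2 at −78 °C, trapping with B(OMe)3 and oxidation of the C–B bond with H2O2–AcOH should give 2-{4-[(tert-butyldimethylsilyl)oxy]-3-methoxyphenyl}-3-hydroxy-8-methoxy-7-[(3-methylbut-2-en-1-yl)oxy]-5-[2-(trimethylsilyl)ethoxy]-4H-chromen-4-one F3. The fluoride conditions of step 13 then convert F3 into 22. The C3 oxygen is introduced after ring closure by a nucleophilic peroxide on boron, which does not attack the prenyl alkene.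

Step 11. The reactive alkoxymethylene ylide may attack the neighbouring aryl ester once the acid chloride is used up. Participation of the ortho ester in the acid chloride may scramble the acyl groups. Acylation at a carbonyl flanked by two ortho substituents may stall. The fallback sets out from 17 and returns at 20. Silylation (TBSCl, imidazole) gives tert-butyldimethylsilyl 2-({4-[(tert-butyldimethylsilyl)oxy]-3-methoxybenzoyl}oxy)-3-methoxy-4-[(3-methylbut-2-en-1-yl)oxy]-6-[2-(trimethylsilyl)ethoxy]benzoate F4, which is treated with one equivalent of 19. Silyl esters of O-acylsalicylic acids acylate phosphorus ylides without touching the aryl ester, and the silanolate set free serves as the internal base. No acid chloride and no second equivalent of ylide are then needed.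

Step 13. Fragmentation of the silylethyl ethers may be slow, above all for the last one, which must leave from a flavonol that is already doubly deprotonated. Prolonged heating of the flavonolate in a basic medium invites oxidative degradation. The fallback sets out from 21 and returns at 22, in two stages. Brief treatment with Bu4NF at 0 °C should remove only the aryl silyl ether and give 2-(4-hydroxy-3-methoxyphenyl)-8-methoxy-7-[(3-methylbut-2-en-1-yl)oxy]-3,5-bis[2-(trimethylsilyl)ethoxy]-4H-chromen-4-one F5. MgBr2·OEt2 in CH2Cl2–MeNO2 should then chelate the C4 carbonyl together with O3 or O5, which are exactly the two ether oxygens to be freed. Bromide attack at silicon releases ethene without a strongly basic medium.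

Step 7. Alkylation may go on to the chelated hydroxyl, or the ambident phenoxide of the very electron-rich ring may be prenylated on carbon. The fallback sets out from 11 and returns at 12. It replaces the phenoxide alkylation by a Mitsunobu reaction with 3-methylbut-2-en-1-ol (PPh3, DIAD, THF, 0 °C). No free phenoxide is present, and the more acidic para hydroxyl is the one that engages. No new compound is formed on the way.

## Further compounds

F1 | step 12 | 2-[2-(triphenyl-λ5-phosphanylidene)acetyl]-6-methoxy-5-[(3-methylbut-2-en-1-yl)oxy]-3-[2-(trimethylsilyl)ethoxy]phenyl 4-[(tert-butyldimethylsilyl)oxy]-3-methoxybenzoate | O=C(C=P(c1ccccc1)(c1ccccc1)c1ccccc1)c1c(OCC[Si](C)(C)C)cc(OCC=C(C)C)c(OC)c1OC(=O)c1ccc(O[Si](C)(C)C(C)(C)C)c(OC)c1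
F2 | step 12 | 2-{4-[(tert-butyldimethylsilyl)oxy]-3-methoxyphenyl}-8-methoxy-7-[(3-methylbut-2-en-1-yl)oxy]-5-[2-(trimethylsilyl)ethoxy]-4H-chromen-4-one | COc1cc(-c2cc(=O)c3c(OCC[Si](C)(C)C)cc(OCC=C(C)C)c(OC)c3o2)ccc1O[Si](C)(C)C(C)(C)C
F3 | step 12 | 2-{4-[(tert-butyldimethylsilyl)oxy]-3-methoxyphenyl}-3-hydroxy-8-methoxy-7-[(3-methylbut-2-en-1-yl)oxy]-5-[2-(trimethylsilyl)ethoxy]-4H-chromen-4-one | COc1cc(-c2oc3c(OC)c(OCC=C(C)C)cc(OCC[Si](C)(C)C)c3c(=O)c2O)ccc1O[Si](C)(C)C(C)(C)C
F4 | step 11 | tert-butyldimethylsilyl 2-({4-[(tert-butyldimethylsilyl)oxy]-3-methoxybenzoyl}oxy)-3-methoxy-4-[(3-methylbut-2-en-1-yl)oxy]-6-[2-(trimethylsilyl)ethoxy]benzoate | CC(C)(C)[Si](C)(C)OC(=O)c1c(OC(=O)c2ccc(O[Si](C)(C)C(C)(C)C)c(OC)c2)c(OC)c(OCC=C(C)C)cc1OCC[Si](C)(C)C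
F5 | step 13 | 2-(4-hydroxy-3-methoxyphenyl)-8-methoxy-7-[(3-methylbut-2-en-1-yl)oxy]-3,5-bis[2-(trimethylsilyl)ethoxy]-4H-chromen-4-one | COc1cc(-c2oc3c(OC)c(OCC=C(C)C)cc(OCC[Si](C)(C)C)c3c(=O)c2OCC[Si](C)(C)C)ccc1O
F0 | step 7 | none | none
A1 | alternative 1 | 4-(benzyloxy)-2-[(tert-butyldimethylsilyl)oxy]furan | CC(C)(C)[Si](C)(C)Oc1cc(OCc2ccccc2)co1
A2 | alternative 1 | methyl 3-bromopropiolate | COC(=O)C#CBr
A3 | alternative 1 | methyl 4-(benzyloxy)-2-bromo-6-[(tert-butyldimethylsilyl)oxy]-3-hydroxybenzoate | COC(=O)c1c(Br)c(O)c(OCc2ccccc2)cc1O[Si](C)(C)C(C)(C)C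
A4 | alternative 2 | 5-acetyl-2-[3-methoxy-4-(methoxymethoxy)phenyl]-3-(methoxymethoxy)-6-(methylsulfanyl)-4H-pyran-4-one | CC(=O)c1c(SC)oc(-c2ccc(OCOC)c(OC)c2)c(OCOC)c1=O
A5 | alternative 2 | methyl methoxyacetate | COCC(=O)OC
A6 | alternative 2 | 5,7-dihydroxy-8,3'-dimethoxy-3,4'-bis(methoxymethoxy)flavone | COCOc1ccc(-c2oc3c(OC)c(O)cc(O)c3c(=O)c2OCOC)cc1OC
A7 | alternative 3 | 2-iodo-6-methoxy-3-(methoxymethoxy)-5-[(3-methylbut-2-en-1-yl)oxy]phenol | COCOc1cc(OCC=C(C)C)c(OC)c(O)c1I
A8 | alternative 3 | 4-ethynyl-2-methoxy-1-(methoxymethoxy)benzene | C#Cc1ccc(OCOC)c(OC)c1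
A9 | alternative 3 | carbon monoxide | [C-]#[O+]
A10 | alternative 3 | 5,4'-bis(methoxymethoxy)-8,3'-dimethoxy-7-(prenyloxy)flavone | COCOc1ccc(-c2cc(=O)c3c(OCOC)cc(OCC=C(C)C)c(OC)c3o2)cc1OC
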